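Readings and results are calculated from invented constants, and the scatter is random.

Slowness is the convenience of this exchange: it takes days, so its first reading can be taken as an average rate and the rest of its time counted in turnovers.

| setting | elm | alder | flask |
|---|---|---|---|
| starting complex | 0.86 M | 0.86 M | 0.86 M |
| incoming ligand | 0.60 equiv | 1.4 equiv | 0.900 equiv |
| remark | run made earlier | run made earlier |  |
| time |  |  | 15 d |

- elm (time / d: complex with one exchanged / %): 0.333: 20; 0.833: 33; 1.67: 36; 4.00: 32; 8.00: 30; 20.0: 29
- alder (time / d: complex with one exchanged / %): 0.333: 40; 0.833: 48; 1.67: 43; 4.00: 36; 8.00: 34; 20.0: 38

(each reading ± 2 percentage points)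

1. time, not beyond 15 d, at which the flask holds most complex with one exchanged
2. the amount of complex with one exchanged, in percent of the starting complex charged, at that time
3. the first time at which complex with one exchanged reaches 21 %, in the same percent



What do the first readings give? Divide the complex with one exchanged at the first reading by that time and by the equivalents e of incoming ligand. This chord κ is 100 % d⁻¹ in elm and 85.8 % d⁻¹ in alder, with mean 93.0 % d⁻¹.

What is κ good for? Its product with e is a rate, and the reciprocal of that rate is a time. For the flask, where incoming ligand is the limiting reagent, that gives 1.20 d: this turnover time τ is the time in which the average rate up to the first reading, a chord and not the rate at the very start, would make complex with one exchanged equal to the starting complex charged, if kept up.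

Does τ say anything about the peak? The highest elm reading stands at 1.67 d, twice the time of the highest alder reading, yet the counts, time divided by each run's own τ, are 0.931 and 1.08.

Isn't that weak? Yes: the readings are widely spaced, and the count of one is a marker read from two runs, not a law. Still, my own reckoning puts the flask's maximum near τ, and the level asked for at its fraction of τ, 0.251 d. For the amount I have just the bracket 36 % to 48 %.

The forecast says 1.1 d, 41 % and 0.23 d, on this ground: “So the best time is the early maximum, not the end.” Its time is earlier than my τ.

The flask gives 1.37 d, 42.1 % and 0.208 d.

    starting complex + incoming ligand ⇌ leaving ligand + complex with one exchanged (K = 2.93, k = 0.0759 M⁻¹ h⁻¹)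
    complex with two exchanged + incoming ligand ⇌ leaving ligand + complex with three exchanged (K = 0.180, k = 0.0358 M⁻¹ h⁻¹)
    complex with one exchanged + incoming ligand ⇌ leaving ligand + complex with two exchanged (K = 2.14, k = 0.0308 M⁻¹ h⁻¹)

The flask's best falls at 1.14 turnovers. The neighbour flask with 0.230 equiv of incoming ligand has run 3.21 turnovers by 15 d, past one, and it ends at 17.3 %, below its best of 18.8 %. One thing holding the flask's peak down is the back step of the first exchange: with the undoing of leaving ligand and complex with one exchanged taken away, the flask's highest amount of complex with one exchanged goes from 42.1 % to 78.9 %.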